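**Retrosynthetic overview**

- The strategy rests on C3 of the phthalide. It is the benzylic stereocentre and also the alkyl-oxygen end (O2–C3) of the five-membered lactone ring (C1 carbonyl, O2, C3, C3a, C7a), so one C–O bond formation can make the only new ring and the C3 configuration together.
- The chain C1'–C14' is cut at C1'–C2': a C3 vinyl group is joined to a C2'–C14' terminal alkene by cross-metathesis, followed by C1'=C2' reduction and removal of the 5-O-benzyl group.
- The 3-vinylphthalide is traced to a 2-methoxy-6-(prop-1-ynyl)benzoic acid, whose carboxylate is delivered to the benzylic carbon of a rhodium pi-allyl formed from the alkyne (lactone ring formed here; the benzene ring is bought).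
- The acid comes from methyl 2,4,6-trihydroxybenzoate: 4-O-benzyl, 2-O-methyl, 6-O-triflate, Sonogashira coupling with propyne, saponification.
- The chain alkene comes from (S)-gamma-valerolactone (C13' stereocentre, C10' carbonyl, C11'–C14') and 9-bromonon-1-ene (C2'–C9') through a Weinreb amide.

Key step: step 6

Assumption: the sense of induction of DIOP in step 6 cannot be assigned in advance; the two enantiomers are equally available, and a first trial settles the choice.
Remark: the gamma-hydroxy ketones of the route (the chain alcohol, all later compounds and the target) can equilibrate with their cyclic hemiketals; they are named and drawn in the open form.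

**Route**

Step 1
Reactants: 1 methyl 2,4,6-trihydroxybenzoate
Product: 2 methyl 4-(benzyloxy)-2,6-dihydroxybenzoate
Conditions: BnOH (1.05 equiv), PPh3, DIAD, THF, 0 °C to rt
Reagents that add atoms: benzyl alcohol, OCc1ccccc1
Why: Mitsunobu etherification should pick the 4-OH, the most acidic phenol and the only one not hydrogen-bonded to the ester, and it avoids the C-benzylation that phloroglucinol anions suffer with benzyl bromide and base.

Step 2
Reactants: 2 methyl 4-(benzyloxy)-2,6-dihydroxybenzoate
Product: 3 methyl 4-(benzyloxy)-2-hydroxy-6-methoxybenzoate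
Conditions: MeI (1.1 equiv), K2CO3 (1.2 equiv), acetone, 40 °C
Reagents that add atoms: iodomethane, CI
Why: Williamson methylation of the symmetric 2,6-diol should stop after one methyl group, because the remaining phenol is then locked in a strong hydrogen bond to the ester carbonyl and is much less nucleophilic.

Step 3
Reactants: 3 methyl 4-(benzyloxy)-2-hydroxy-6-methoxybenzoate
Product: 4 methyl 4-(benzyloxy)-2-methoxy-6-[(trifluoromethanesulfonyl)oxy]benzoate
Conditions: Tf2O, pyridine, CH2Cl2, 0 °C
Reagents that add atoms: trifluoromethanesulfonic anhydride, O=S(=O)(OS(=O)(=O)C(F)(F)F)C(F)(F)F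
Why: O-sulfonylation of the single remaining phenol is standard for salicylate esters and touches neither the benzyl ether nor the methyl ester.

Step 4
Reactants: 4 methyl 4-(benzyloxy)-2-methoxy-6-[(trifluoromethanesulfonyl)oxy]benzoate; 5 propyne
Product: 6 methyl 4-(benzyloxy)-2-methoxy-6-(prop-1-yn-1-yl)benzoate
Conditions: PdCl2(PPh3)2 (5 mol %), CuI (10 mol %), Et3N, DMF, propyne (3 equiv), sealed tube, 60 °C
Reagents that add atoms: none
Why: Sonogashira coupling should proceed because the triflate is ortho to the ester and only meta to the two alkoxy groups, so oxidative addition to zerovalent palladium is not retarded.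

Step 5
Reactants: 6 methyl 4-(benzyloxy)-2-methoxy-6-(prop-1-yn-1-yl)benzoate
Product: 7 4-(benzyloxy)-2-methoxy-6-(prop-1-yn-1-yl)benzoic acid
Conditions: aq. KOH (2 M), MeOH/THF, 65 °C; then 1 M HCl, 0 °C, to pH 3
Reagents that add atoms: potassium hydroxide, [K+].[OH-]
Why: Saponification of the di-ortho-substituted ester is slowed but not blocked by the slim linear alkyne, hydroxide does not isomerise an aryl methyl alkyne, and cold mild acidification avoids acid-promoted cyclisation of the ortho-alkynyl acid.

Step 6
Reactants: 7 4-(benzyloxy)-2-methoxy-6-(prop-1-yn-1-yl)benzoic acid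
Product: 9 (S)-5-(benzyloxy)-7-methoxy-3-vinylisobenzofuran-1(3H)-one, via aryl allene acid 8 (not isolated)
Conditions: [Rh(cod)Cl]2 (2.5 mol %), DIOP (6 mol %) of the enantiomeric series that gives the (S)-lactone, ClCH2CH2Cl (0.05 M), 80 °C
Reagents that add atoms: none
Why: Proposed new method: the acid O–H should add oxidatively to monovalent rhodium to give a trivalent rhodium hydride carboxylate, which hydrometalates the aryl methyl alkyne and undergoes beta-hydride elimination from the methyl group to the aryl allene 8; re-insertion of 8 into Rh–H gives a 1-aryl pi-allyl complex, and C–O reductive elimination at its benzylic end forms O2–C3 and returns monovalent rhodium. The closest known reaction type is the rhodium/DIOP-catalysed, branched-selective and enantioselective addition of carboxylic acids to allenes and to methyl-substituted alkynes, 1-arylpropynes included, which has also been run intramolecularly as a macrolactonisation; its use on an ortho-alkynylbenzoic acid to close a five-membered lactone is the untested part. The lactone ring closes in a 5-exo mode by attack of the tethered carboxylate oxygen on the benzylic allyl carbon, since attack at the CH2 end would need a seven-membered ring. The C3 configuration is set by the C2-symmetric bisphosphine on rhodium, which distinguishes the two faces of the allyl terminus in the inner-sphere C–O bond formation. The step needs chemoselectivity for the hydride/allene pathway over direct oxy-cyclisation of the carboxylate onto the alkyne (to an isocoumarin or an alkylidene phthalide); this rests on the base-free, chloride-bound and phosphine-ligated rhodium centre being a weak pi-acid, while the alkyne methyl group supplies the propargylic hydrogens that open the allene pathway and the short ortho tether fixes the site of C–O bond formation.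

Step 7
Reactants: 10 (S)-gamma-valerolactone
Product: 11 (S)-4-hydroxy-N-methoxy-N-methylpentanamide
Conditions: Me(MeO)NH·HCl (1.5 equiv), iPrMgCl (3 equiv), THF, −20 to 0 °C; crude product used at once
Reagents that add atoms: N,O-dimethylhydroxylamine hydrochloride, CNOC.Cl
Why: Weinreb aminolysis of the lactone by the magnesium amide cleaves the acyl C–O bond only, so the carbinol stereocentre is untouched.

Step 8
Reactants: 11 (S)-4-hydroxy-N-methoxy-N-methylpentanamide
Product: 12 (S)-4-[(tert-butyldimethylsilyl)oxy]-N-methoxy-N-methylpentanamide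
Conditions: TBSCl, imidazole, DMF, rt
Reagents that add atoms: tert-butyldimethylsilyl chloride, CC(C)(C)[Si](C)(C)Cl
Why: Silylation of the secondary alcohol stops the hydroxy amide from closing back to the lactone and removes the acidic proton before the Grignard step.

Step 9
Reactants: 12 (S)-4-[(tert-butyldimethylsilyl)oxy]-N-methoxy-N-methylpentanamide; 13 9-bromonon-1-ene
Product: 15 (S)-2-[(tert-butyldimethylsilyl)oxy]tetradec-13-en-5-one, via non-8-en-1-ylmagnesium bromide 14 (not isolated)
Conditions: 13 (1.5 equiv), Mg turnings, I2 (cat.), THF, 40 °C; then 12, THF, 0 °C; aq. NH4Cl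
Reagents that add atoms: none
Why: Grignard addition to the Weinreb amide stops at the ketone stage because the magnesium-chelated tetrahedral adduct survives until work-up.

Step 10
Reactants: 15 (S)-2-[(tert-butyldimethylsilyl)oxy]tetradec-13-en-5-one
Product: 16 (S)-2-hydroxytetradec-13-en-5-one
Conditions: HF·pyridine, pyridine, THF, 0 °C to rt
Reagents that add atoms: none
Why: Fluoride-driven desilylation under buffered conditions frees the alcohol without dehydrating the gamma-hydroxy ketone, and no bond to the stereocentre is broken.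

Step 11
Reactants: 9 (S)-5-(benzyloxy)-7-methoxy-3-vinylisobenzofuran-1(3H)-one; 16 (S)-2-hydroxytetradec-13-en-5-one
Product: 17 (S)-5-(benzyloxy)-3-[(S,E)-13-hydroxy-10-oxotetradec-1-en-1-yl]-7-methoxyisobenzofuran-1(3H)-one
Conditions: second-generation Hoveyda–Grubbs catalyst (5 mol %), 16 (2.5 equiv), 1,4-benzoquinone (10 mol %), CH2Cl2, 40 °C
Reagents that add atoms: none
Why: Olefin cross-metathesis between an excess of the unhindered terminal alkene and the slower 1-aryl allylic carboxylate alkene is driven by loss of ethylene, tolerates the free alcohol and ketone, and does not involve C3; the alkene geometry (mainly E expected) is of no consequence.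

Step 12
Reactants: 17 (S)-5-(benzyloxy)-3-[(S,E)-13-hydroxy-10-oxotetradec-1-en-1-yl]-7-methoxyisobenzofuran-1(3H)-one
Product: 18 (S)-5-(benzyloxy)-3-[(S)-13-hydroxy-10-oxotetradecyl]-7-methoxyisobenzofuran-1(3H)-one
Conditions: KO2C–N=N–CO2K (excess, in portions), AcOH (slow addition), CH2Cl2, rt
Reagents that add atoms: none
Why: Diimide transfers two hydrogens to C1'=C2' in a concerted step and cannot hydrogenolyse the allylic and benzylic C3–O2 bond or the benzyl ether, and this diimide source contains no hydrazide that could condense with the C10' ketone.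

Step 13
Reactants: 18 (S)-5-(benzyloxy)-3-[(S)-13-hydroxy-10-oxotetradecyl]-7-methoxyisobenzofuran-1(3H)-one
Product: 19 (S)-5-hydroxy-3-[(S)-13-hydroxy-10-oxotetradecyl]-7-methoxyisobenzofuran-1(3H)-one
Conditions: H2 (1 atm), palladium on carbon (10% Pd/C), EtOAc, rt
Reagents that add atoms: none
Why: Hydrogenolysis of the aryl benzyl ether under neutral low-pressure conditions should leave the saturated 3-alkylphthalide C–O bond, the ketone and both stereocentres intact.

**Compound list**

1 | methyl 2,4,6-trihydroxybenzoate | COC(=O)c1c(O)cc(O)cc1O | starting material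
2 | methyl 4-(benzyloxy)-2,6-dihydroxybenzoate | COC(=O)c1c(O)cc(OCc2ccccc2)cc1O | intermediate
3 | methyl 4-(benzyloxy)-2-hydroxy-6-methoxybenzoate | COC(=O)c1c(O)cc(OCc2ccccc2)cc1OC | intermediate
4 | methyl 4-(benzyloxy)-2-methoxy-6-[(trifluoromethanesulfonyl)oxy]benzoate | COC(=O)c1c(OC)cc(OCc2ccccc2)cc1OS(=O)(=O)C(F)(F)F | intermediate
5 | propyne | CC#C | starting material
6 | methyl 4-(benzyloxy)-2-methoxy-6-(prop-1-yn-1-yl)benzoate | CC#Cc1cc(OCc2ccccc2)cc(OC)c1C(=O)OC | intermediate
7 | 4-(benzyloxy)-2-methoxy-6-(prop-1-yn-1-yl)benzoic acid | CC#Cc1cc(OCc2ccccc2)cc(OC)c1C(=O)O | intermediate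
8 | 4-(benzyloxy)-2-methoxy-6-(propa-1,2-dien-1-yl)benzoic acid (not isolated) | C=C=Cc1cc(OCc2ccccc2)cc(OC)c1C(=O)O | intermediate
9 | (S)-5-(benzyloxy)-7-methoxy-3-vinylisobenzofuran-1(3H)-one | COc1cc(OCc3ccccc3)cc2c1C(=O)O[C@H]2C=C | intermediate
10 | (S)-gamma-valerolactone | O=C1CC[C@H](C)O1 | starting material
11 | (S)-4-hydroxy-N-methoxy-N-methylpentanamide | CON(C)C(=O)CC[C@H](C)O | intermediate
12 | (S)-4-[(tert-butyldimethylsilyl)oxy]-N-methoxy-N-methylpentanamide | CON(C)C(=O)CC[C@H](C)O[Si](C)(C)C(C)(C)C | intermediate
13 | 9-bromonon-1-ene | C=CCCCCCCCBr | starting material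
14 | non-8-en-1-ylmagnesium bromide (not isolated) | C=CCCCCCCC[Mg]Br | intermediate
15 | (S)-2-[(tert-butyldimethylsilyl)oxy]tetradec-13-en-5-one | C=CCCCCCCCC(=O)CC[C@H](C)O[Si](C)(C)C(C)(C)C | intermediate
16 | (S)-2-hydroxytetradec-13-en-5-one | C=CCCCCCCCC(=O)CC[C@H](C)O | intermediate
17 | (S)-5-(benzyloxy)-3-[(S,E)-13-hydroxy-10-oxotetradec-1-en-1-yl]-7-methoxyisobenzofuran-1(3H)-one | COc1cc(OCc3ccccc3)cc2c1C(=O)O[C@H]2/C=C/CCCCCCCC(=O)CC[C@H](C)O | intermediate
18 | (S)-5-(benzyloxy)-3-[(S)-13-hydroxy-10-oxotetradecyl]-7-methoxyisobenzofuran-1(3H)-one | COc1cc(OCc3ccccc3)cc2c1C(=O)O[C@H]2CCCCCCCCCC(=O)CC[C@H](C)O | intermediate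
19 | (S)-5-hydroxy-3-[(S)-13-hydroxy-10-oxotetradecyl]-7-methoxyisobenzofuran-1(3H)-one | COc1cc(O)cc2c1C(=O)O[C@H]2CCCCCCCCCC(=O)CC[C@H](C)O | target

Total step count: 13. Longest linear sequence: 9 steps (steps 1–6, then 11–13).

**Steps most likely to fail**

1. Step 6. Direct oxy-cyclisation of the carboxylate onto the alkyne may outrun the hydride/allene pathway, or the ligand may discriminate the faces of the allyl terminus poorly. The fallback uses known chemistry, sets out from 4 and returns at 9. Suzuki–Miyaura coupling of 4 with potassium vinyltrifluoroborate (PdCl2(dppf), Cs2CO3, THF/H2O, 80 °C) would give methyl 4-(benzyloxy)-2-methoxy-6-vinylbenzoate F1. Lemieux–Johnson cleavage (OsO4 cat., NaIO4, 2,6-lutidine, dioxane/H2O) would give methyl 4-(benzyloxy)-2-formyl-6-methoxybenzoate F2. Enantioselective addition of divinylzinc, Zn(CH=CH2)2, catalysed by a chiral amino alcohol (toluene/Et2O, 0 °C) would give methyl 4-(benzyloxy)-2-[(S)-1-hydroxyprop-2-en-1-yl]-6-methoxybenzoate F3. Its alkoxide should close onto the ortho ester on work-up with catalytic TsOH to give 9.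

2. Step 11. Initiation at the hindered 1-aryl allylic carboxylate alkene may be so slow that only the chain alkene homodimerises, or a ruthenium hydride may move the double bond into conjugation and destroy C3. The fallback replaces metathesis by hydroboration and B-alkyl Suzuki coupling; it sets out from 9 and 12 and returns at 19.
   - Commercial 7-bromohept-1-ene and Mg would give hept-6-en-1-ylmagnesium bromide F4, which with 12 would give (S)-2-[(tert-butyldimethylsilyl)oxy]dodec-11-en-5-one F5.
   - Cleavage with OsO4 cat./NaIO4 would give (S)-10-[(tert-butyldimethylsilyl)oxy]-7-oxoundecanal F6.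
   - Aldehyde-selective Takai olefination (CrCl2, CHI3, THF) would give (S,E)-2-[(tert-butyldimethylsilyl)oxy]-12-iodododec-11-en-5-one F7, and HF·pyridine would give (S,E)-2-hydroxy-12-iodododec-11-en-5-one F8.
   - Terminal-selective hydroboration of 9 with 9-BBN (THF, rt) would give (S)-3-[2-(9-borabicyclo[3.3.1]nonan-9-yl)ethyl]-5-(benzyloxy)-7-methoxyisobenzofuran-1(3H)-one F9.
   - Coupling of F9 with F8 (PdCl2(dppf), AsPh3, Cs2CO3, DMF/H2O, rt) would give (S)-5-(benzyloxy)-3-[(S,E)-13-hydroxy-10-oxotetradec-3-en-1-yl]-7-methoxyisobenzofuran-1(3H)-one F10.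
   - The C3'=C4' alkene of F10 is remote from the lactone C–O bond, so one hydrogenation (H2, 10% Pd/C, EtOAc) should reduce it and cleave the benzyl ether to give 19.

3. Step 12. Diimide may disproportionate faster than it reduces the trans-disubstituted, allylically oxygenated alkene, leaving conversion incomplete. The fallback sets out from 17 and returns at 18: homogeneous catalytic hydrogenation with RhCl(PPh3)3 (5 mol %) under H2 (1 atm) in benzene/EtOH at rt. This reduces disubstituted alkenes without hydrogenolysing allylic or benzylic C–O bonds or benzyl ethers, and it makes no new compound.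

**Further compounds**

F1 | step 6 | methyl 4-(benzyloxy)-2-methoxy-6-vinylbenzoate | C=Cc1cc(OCc2ccccc2)cc(OC)c1C(=O)OC
F2 | step 6 | methyl 4-(benzyloxy)-2-formyl-6-methoxybenzoate | O=Cc1cc(OCc2ccccc2)cc(OC)c1C(=O)OC
F3 | step 6 | methyl 4-(benzyloxy)-2-[(S)-1-hydroxyprop-2-en-1-yl]-6-methoxybenzoate | C=C[C@H](O)c1cc(OCc2ccccc2)cc(OC)c1C(=O)OC
F4 | step 11 | hept-6-en-1-ylmagnesium bromide | C=CCCCCC[Mg]Br
F5 | step 11 | (S)-2-[(tert-butyldimethylsilyl)oxy]dodec-11-en-5-one | C=CCCCCCC(=O)CC[C@H](C)O[Si](C)(C)C(C)(C)C
F6 | step 11 | (S)-10-[(tert-butyldimethylsilyl)oxy]-7-oxoundecanal | O=CCCCCCC(=O)CC[C@H](C)O[Si](C)(C)C(C)(C)C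
F7 | step 11 | (S,E)-2-[(tert-butyldimethylsilyl)oxy]-12-iodododec-11-en-5-one | I/C=C/CCCCCC(=O)CC[C@H](C)O[Si](C)(C)C(C)(C)C
F8 | step 11 | (S,E)-2-hydroxy-12-iodododec-11-en-5-one | I/C=C/CCCCCC(=O)CC[C@H](C)O
F9 | step 11 | (S)-3-[2-(9-borabicyclo[3.3.1]nonan-9-yl)ethyl]-5-(benzyloxy)-7-methoxyisobenzofuran-1(3H)-one | COc1cc(OCc3ccccc3)cc2c1C(=O)O[C@H]2CCB4C5CCCC4CCC5
F10 | step 11 | (S)-5-(benzyloxy)-3-[(S,E)-13-hydroxy-10-oxotetradec-3-en-1-yl]-7-methoxyisobenzofuran-1(3H)-one | COc1cc(OCc3ccccc3)cc2c1C(=O)O[C@H]2CC/C=C/CCCCCC(=O)CC[C@H](C)O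
F0 | step 12 | none | none
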